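The closed, stirred vessel called alder is the flask asked about; ash is the earlier run with less starting material.

| flask | starting material | activator | protic impurity | remark | time |
|---|---|---|---|---|---|
| alder | 40 mM | 1.1 equiv | 40 mM | the very flask that is asked about, followed so far |  |
| ash | 27 mM | 1.1 equiv | 40 mM | run made earlier |  |
| flask | 40 mM | 1.10 equiv | 40.0 mM |  | 30 h |

| run | time / h | activated form / % | ring / % | starting material / % |
|---|---|---|---|---|
| alder | 0.333 | 7.7 | 0.5 | 88.9 |
| alder | 0.500 | 9.1 | 0.4 | 84.0 |
| alder | 1.00 | 13.0 | 3.7 | 69.7 |
| alder | 2.00 | 10.8 | 9.2 | 52.7 |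
| alder | 4.00 | 6.5 | 17.2 | 35.3 |
| alder | 6.00 | 3.8 | 20.8 | 28.0 |
| alder | 12.0 | 0.7 | 25.0 | 21.3 |
| ash | 0.333 | 5.4 | 0.6 | 92.4 |
| ash | 0.500 | 7.6 | 0.8 | 88.4 |
| ash | 1.00 | 9.7 | 2.8 | 79.2 |
| ash | 2.00 | 10.2 | 7.9 | 64.8 |
| ash | 4.00 | 6.9 | 14.3 | 49.2 |
| ash | 6.00 | 4.1 | 19.2 | 42.0 |
| ash | 12.0 | 0.4 | 23.5 | 35.1 |

(standard deviation of a reading: 0.3 percentage points)

- the best time, 30 h at the latest, for activated form
- the amount of activated form, in percent of the starting material charged, at that time

By 0.333 h, alder has lost 11.1 % of its starting material and ash 7.60 %. That ratio of 1.46 sits beside a ratio of charges of 1.48 at equal equivalents, so I take the early loss of starting material to follow activator concentration. In alder the readings of the activated form, the reactive intermediate, rise 3.9 percentage points in 0.500 h, then fall 2.2 points in 1.00 h. Setting these slopes at their midpoints and interpolating to zero puts the top near 1.33 h, and I commit to about the nearest reading, 13.0 %.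

So I expect the top to scale with the equivalents of activator and carry the peak per equivalent, the highest activated-form reading in alder divided by its equivalents of activator: 0.118. The weak link is that scaling: ash, at equal equivalents and equal protic impurity, has its highest reading at 10.2 %, lower than the highest in alder, so I reforge the rule to hold starting material at 40 mM and protic impurity at 40.0 mM.

The forecast gives 1.3 h (0.95 h to 1.7 h) and 13.2 % (12.5 % to 14.2 %): “At about 1.3–1.5 h they balance, giving a maximum near 13%.”

The flask peaks at 1.17 h with 12.7 %, inside the forecast's ranges. At 1.28 h making over using stands at 0.946, already past the top.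

    starting material + activated form → open dimer (k = 0.390 L mol⁻¹ min⁻¹)
    activator → decomposed reagent (k = 2.20 × 10⁻⁴ min⁻¹)
    activator + protic impurity → quenched reagent (k = 0.0880 L mol⁻¹ min⁻¹)
    activated form → ring (k = 0.00710 min⁻¹)
    starting material + activator → activated form (k = 0.130 L mol⁻¹ min⁻¹)

The peak per equivalent times 1.10 equiv gives back the alder reading it came from, 13.0 %. At 1.90 equiv, other charges and the time as here, it gives 22.5 %; the computed neighbour reaches 20.6 %, above the high end the forecast gave for this flask.

The data were generated by integration with constants of no real substance; scatter was added.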